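Labdane numbering (C1–C20; C17 on C8, C18 and C19 on C4, C20 on C10) is used for atoms at every stage, including the open-chain precursors.

## Analysis of the target

Target 27 is a labdane: a trans-fused decalin (ring A = C1–C5 and C10, ring B = C5–C10) with geminal methyls on C4, an angular methyl on C10, and on C9 a six-carbon chain C11–C16 that ends in the methyl ester C15 and carries the methyl C16 on C13. It has six stereocentres. C5, C6, C8, C9 and C10 lie on ring B, and C13 (S) is separated from them by two methylene groups and must be set independently. On ring B the C10 methyl, the C8 methyl, the C9 chain and the C6 acetoxy group are β, while H5, H9 and the C8 hydroxyl are α. The acetate is therefore axial and syn to the axial methyls on C4, C8 and C10, and the equatorial tertiary hydroxyl is anti to it. The sensitive features are the tertiary C8 hydroxyl β to C6 (retro-aldol cleavage and dehydration once C6 is a ketone), the hindered acetate that must be installed beside a free tertiary alcohol, and the methyl ester. The difficulty is the density of fully substituted carbons: C4, C8 and C10 are quaternary, C5 sits between two of them, and the contiguous centres C8–C9–C10–C5 must be set both relative to one another and in absolute terms. The strategy rests on one observation: the C8 carbinol oxygen, C8 with its methyl C17, C7, the oxygenated C6 and C5 are the five ring atoms of a 3-oxygenated 2-methylfuran. The furan can act as the diene that builds ring B, and its oxygen can travel as a C5–O–C8 bridge and end as the tertiary hydroxyl.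

## Retrosynthetic reasoning

**27 to 26.** The last operation is saturation of C11=C12. This alkene is only the trace of the fragment union and carries no stereochemical information, so its removal is left to the end, when nothing else in the molecule is reducible under the conditions.

**26 to 25 to 24.** The acetate is taken back to the 6β,8α-diol 25 and this to the C6 ketone 24. The cut is made here because the β face of C6 is covered by three axial methyl groups, so hydride can only enter from the α face and deliver the axial 6β alcohol. A ketone at C6 is also the handle needed for the next disconnection.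

**24 to 23.** The C5–H bond is exchanged for a C5–O bond to the C8 oxygen. In 23 the C8 oxygen is an ether bridge α to the C6 carbonyl, so a two-electron reduction cleaves exactly this bond and no other. The forward step must also deliver H5 on the α face. This disconnection turns ring B into a 7-oxanorbornane, which is what makes the furan visible.

**23 to 22.** The ketone is taken back to its silyl enol ether C6=C7, the form in which a cycloadduct of a 3-silyloxyfuran is born. Keeping it masked during the basic fragment union protects the bridge from β-elimination.

**22 to 16 and 21.** The C11=C12 bond is cut by a Wittig disconnection. C11 is the formyl carbon that the cycloaddition leaves on C9, and the four-carbon partner C12–C15 contains the only remote stereocentre. Ylide 21 comes from phosphonium salt 20, this from iodide 19, and 19 by iododecarboxylation of half-ester 18, whose C13 centre is set by desymmetrising alcoholysis of the prochiral anhydride 17.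

**16 to 14.** The key disconnection is a retro-[4+2] that cuts C5–C10 and C8–C9. It opens rings A and B together, removes four stereocentres and leaves the achiral furan enal 14. All relative stereochemistry then follows from the geometry of the tether and of the E alkene, and the absolute sense from a chiral amine that activates the enal as its iminium ion.

**14 to 13 to 12.** The silyloxyfuran is the O-silylated enol form of furan-3(2H)-one 13, and the enal comes from the allylic alcohol of 12. The alcohol is oxidised before silylation so that no hydroxyl competes for the silyl triflate and no protecting group is needed.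

**12 to 10 to 9 to 8.** The furanone ring is opened at the C8–O bond to the γ-hydroxy ynone 10. The forward reaction is a net hydration and cyclisation in which the C5 hydroxyl becomes the ring oxygen. 10 is the C-acetylation product of the acetylide of propargylic alcohol 9, and 9 is the ethynylation product of aldehyde 8 (C5–C6 bond). These are reliable acyl-anion-equivalent steps on a neopentyl aldehyde.

**8 to 7 to 5 and 6.** Both functional groups of 8 arise by hydride reduction of the cyano ester 7. Its trisubstituted E alkene C9=C10 is cut by a Horner–Wadsworth–Emmons disconnection to methyl ketone 5 and phosphonate 6.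

**5 to 4 to 2 and 3, and 2 to 1.** The quaternary carbon C4 is made by cutting C3–C4: alkylation of the anion of isobutyronitrile 3 with the ketal-protected chloride 2, which is made from chloroketone 1. The nitrile carbon becomes C5.

## Alternatives that were turned down

**Alternative 1:** The disconnection cuts C1–C10 and C9–C11 on a ring B enone, 3-methylcyclohex-2-en-1-one A1.
- Key step: a monovalent copper salt with a chiral N-heterocyclic carbene ligand adds the homoprenyl Grignard reagent A2 to C10, and the enolate is alkylated at C9 by the side-chain iodide A3. The product is ketone A4, which carries the C10 methyl, the homoprenyl arm and the whole C11–C16 chain.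
- For: the route is convergent, and the asymmetric conjugate addition that builds the C10 quaternary centre is well established for enones of this kind. The side chain arrives complete with C13. On precedent and on the side-chain union this alternative is stronger than the chosen route, whose key step is untested and whose chain is attached at a crowded aldehyde.
- Against: the magnesium enolate next to the new quaternary carbon must be alkylated by an unactivated primary iodide, which is slow and invites proton exchange that scrambles C9. In A4, C5 and C6 are still unfunctionalised methylenes, so closing C4–C5, setting C5, oxidising C6 and building the C8 methyl carbinol all remain.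
- Comparison: the chosen strategy gives up precedent but delivers both rings, four stereocentres and both ring oxygens in one step.

**Alternative 2:** Ring B is taken from 2,6-dimethyl-1,4-benzoquinone A5, and ring A is cut at C1–C10 and C4–C5.
- Key step: a chiral oxazaborolidinium Lewis acid activates A5 towards the silyloxydiene A6. Michael-type attack at C10 is followed by closure at C5, and basic work-up hydrolyses the enol ether and equilibrates the ring fusion, to give the trans-fused trione A7.
- For: the starting materials are flat and cheap. The quinone supplies C6 with its oxygen, C8 with C17 and C10 with C20. Quinone cycloadditions under this kind of catalysis are mature, and the trans fusion is secured thermodynamically. These points are stronger than in the chosen route.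
- Against: the reacting diene terminus C4 is fully substituted, so the second bond must join it to C5 in a hindered stepwise closure. A7 has an oxygen at C2 that must be deleted. It has a ketone at C9, where the complete six-carbon chain must be added next to quaternary C10 and the oxygen then removed with control of H9. C8 still needs its α hydroxyl. Differentiating three carbonyl groups costs many redox steps.
- Comparison: the chosen cycloadduct already carries C11 on C9 with the right configuration, has the C6 and C8 oxygens in differentiated form, and has no superfluous oxygen.

**Alternative 3:** Both rings are cut from the acyclic malonate enone A8, at C5–C10 and C6–C7.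
- Key step: methoxide, with a cinchona-derived amine–thiourea to bias the first step, triggers a 6-exo Michael addition of the malonate carbon C5 to C10. A Claisen condensation of the methyl ketone carbon C7 onto one ester (C6) then gives the bicyclic dione ester A9.
- For: the reagents are very cheap and both rings form in one pot. The Claisen step ends in a stabilised 1,3-dione enolate, a better thermodynamic sink than the chosen cycloaddition, which can revert.
- Against: the Michael step must join a fully substituted malonate carbon flanked by quaternary C4 to a β,β-disubstituted enone carbon. Such a nucleophile responds poorly to hydrogen-bonding catalysts, so control at C10 is doubtful. A9 has no substituent at C9, and the doubly activated C7 would compete in any alkylation. The C5 ester must be excised with control of H5, and the C8 methyl carbinol is still missing.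
- Comparison: the chosen strategy sets C9 with C11 attached and the C8 carbinol in the same step, and no carbon has to be removed.

Key step: step 11

Assumption 1: the quinidine-derived catalyst of step 12 is taken to open anhydride 17 to the S half-ester 18; should the sense be the reverse, the pseudo-enantiomeric quinine-derived diether is used instead and nothing else changes.

Assumption 2: the Wittig reaction of step 15 is taken to give the Z alkene, as drawn for 22–26; an E isomer would be carried through in the same way, because the alkene is hydrogenated in step 20.

Remark: 9–13 are racemic at their single stereocentre, which disappears in step 10.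

## Steps

Step 1
Reactants: 1 5-chloropentan-2-one
Product: 2 2-(3-chloropropyl)-2-methyl-1,3-dioxolane
Conditions: HOCH2CH2OH, TsOH·H2O (cat.), toluene, reflux, azeotropic removal of water
Reagents that add atoms: ethylene glycol, OCCO
Why: Acid-catalysed ketalisation driven by removal of water; the ketone must be masked so that the chloride can be used as an electrophile without cyclopropane formation.

Step 2
Reactants: 3 isobutyronitrile; 2 2-(3-chloropropyl)-2-methyl-1,3-dioxolane
Product: 4 2,2-dimethyl-5-(2-methyl-1,3-dioxolan-2-yl)pentanenitrile
Conditions: LiN(iPr)2, THF, −78 °C; then 2, DMPU, −78 → 25 °C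
Reagents that add atoms: none
Why: SN2 alkylation of the lithiated nitrile with a primary chloride forms C3–C4 and the quaternary carbon C4; the product has no α-hydrogen, so over-alkylation is impossible.

Step 3
Reactants: 4 2,2-dimethyl-5-(2-methyl-1,3-dioxolan-2-yl)pentanenitrile
Product: 5 2,2-dimethyl-6-oxoheptanenitrile
Conditions: 1 M HCl, acetone, 25 °C
Reagents that add atoms: water, O
Why: Acid-catalysed ketal hydrolysis; the tertiary nitrile is inert under these conditions.

Step 4
Reactants: 5 2,2-dimethyl-6-oxoheptanenitrile; 6 triethyl phosphonoacetate
Product: 7 ethyl (E)-7-cyano-3,7-dimethyloct-2-enoate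
Conditions: NaH, THF, 0 °C; then 5, 0 → 65 °C; the minor Z isomer is removed by chromatography
Reagents that add atoms: none
Why: Horner–Wadsworth–Emmons olefination of a methyl ketone forms C9=C10; the E isomer should predominate and is purified at this simple stage because the alkene geometry later fixes C9 relative to C10.

Step 5
Reactants: 7 ethyl (E)-7-cyano-3,7-dimethyloct-2-enoate
Product: 8 (E)-8-hydroxy-2,2,6-trimethyloct-6-enal
Conditions: iBu2AlH (3.5 equiv), CH2Cl2, −78 → 0 °C; then 1 M HCl, 0 °C
Reagents that add atoms: water, O
Why: Hydride reduction takes the enoate to the allylic alcohol (1,2-reduction) and the hindered nitrile to the N-aluminio imine, which is hydrolysed to the C5 aldehyde on work-up; the alkene geometry is untouched.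

Step 6
Reactants: 8 (E)-8-hydroxy-2,2,6-trimethyloct-6-enal
Product: 9 (E)-4,4,8-trimethyldec-8-en-1-yne-3,10-diol (racemic)
Conditions: HC≡CMgBr (2.5 equiv), THF, 0 °C; then aq. NH4Cl
Reagents that add atoms: ethynylmagnesium bromide, C#C[Mg]Br
Why: Grignard addition of a small acetylide to the neopentyl aldehyde forms C5–C6; one equivalent is consumed by the hydroxyl group, and the new carbinol centre is of no consequence.

Step 7
Reactants: 9 (E)-4,4,8-trimethyldec-8-en-1-yne-3,10-diol
Product: 10 (E)-5,12-dihydroxy-6,6,10-trimethyldodec-10-en-3-yn-2-one (racemic)
Conditions: nBuLi (3.1 equiv), THF, −78 → −20 °C; then MeC(O)N(OMe)Me, −78 → 0 °C; aq. NH4Cl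
Reagents that add atoms: N-methoxy-N-methylacetamide, CC(=O)N(C)OC
Why: C-acylation of the lithium acetylide with an N-methoxy-N-methylamide forms C7–C8; the chelated tetrahedral adduct survives until work-up, so the ynone never meets the alkoxides, and alkoxides do not react with this acyl donor.

Step 8
Reactants: 10 (E)-5,12-dihydroxy-6,6,10-trimethyldodec-10-en-3-yn-2-one
Product: 12 2-[(E)-8-hydroxy-2,6-dimethyloct-6-en-2-yl]-5-methylfuran-3(2H)-one (racemic), via enaminone 11 (not isolated)
Conditions: Et2NH, EtOH, 25 °C; then 1 M HCl, THF, 25 °C
Reagents that add atoms: water, O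
Why: Conjugate addition of the secondary amine to the ynone gives enaminone 11; on acidification the C5 hydroxyl adds to the C8 carbonyl, water is lost and the iminium is hydrolysed (furan-3(2H)-one synthesis from a γ-hydroxy ynone), so that the carbonyl ends at C6 and the C5 oxygen becomes the ring oxygen.

Step 9
Reactants: 12 2-[(E)-8-hydroxy-2,6-dimethyloct-6-en-2-yl]-5-methylfuran-3(2H)-one
Product: 13 (E)-3,7-dimethyl-7-(5-methyl-3-oxo-2,3-dihydrofuran-2-yl)oct-2-enal (racemic)
Conditions: MnO2 (excess), CH2Cl2, 25 °C
Reagents that add atoms: none
Why: Selective allylic oxidation with MnO2 gives the enal without E/Z isomerisation; the furanone is not oxidised.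

Step 10
Reactants: 13 (E)-3,7-dimethyl-7-(5-methyl-3-oxo-2,3-dihydrofuran-2-yl)oct-2-enal
Product: 14 (E)-7-[3-(tert-butyldimethylsilyloxy)-5-methylfuran-2-yl]-3,7-dimethyloct-2-enal
Conditions: TBSOTf (1.1 equiv), Et3N, CH2Cl2, −78 °C
Reagents that add atoms: tert-butyldimethylsilyl trifluoromethanesulfonate, CC(C)(C)[Si](C)(C)OS(=O)(=O)C(F)(F)F
Why: Soft enolisation: the basic vinylogous-ester carbonyl of the furanone is O-silylated and Et3N removes H5, which gives the aromatic 3-silyloxyfuran (silyl enol ether formation); with one equivalent of triflate at −78 °C the far less basic enal should not be converted into a silyl dienol ether.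

Step 11
Reactants: 14 (E)-7-[3-(tert-butyldimethylsilyloxy)-5-methylfuran-2-yl]-3,7-dimethyloct-2-enal
Product: 16 5α,8α-epoxy-6-(tert-butyldimethylsilyloxy)-12,13,14,15,16-pentanorlabd-6-en-11-al, via iminium ion 15 (not isolated)
Conditions: (2S,5S)-5-benzyl-2-tert-butyl-3-methylimidazolidin-4-one·CF3CO2H (20 mol %), CH2Cl2, H2O (2 equiv), −40 → −10 °C
Reagents that add atoms: none
Why: Proposed new method: enal 14 condenses with the amine salt to the iminium ion 15, and the tethered 3-silyloxyfuran adds across C9=C10 of this LUMO-lowered dienophile in a normal-demand intramolecular Diels–Alder reaction that is expected to be asynchronous, with C5–C10 leading and C8–C9 closing the furanyl cation onto the enamine, before hydrolysis releases 16 and the amine. The closest known reaction types are the iminium-catalysed intramolecular Diels–Alder reaction of trienals, the iminium-catalysed Mukaiyama–Michael addition of silyloxyfurans to enals and the Lewis acid-promoted intramolecular Diels–Alder reaction of furans, none of which has joined a β,β-disubstituted enal to a furan carbon that bears a tertiary alkyl group. Ring A closes as the tether ring through the C5–C10 bond (6-exo-trig with respect to the enal), and ring B closes as the cycloadduct ring through both new bonds, the furan oxygen remaining as the C5–O–C8 bridge. The four-carbon tether can reach C10 only from the side of the oxygen bridge, so C1 is exo and the C10 methyl lies anti to the bridge, which fixes C5 and C8 relative to C10. Suprafacial addition to the E alkene keeps the iminium carbon C11 cis to the C10 methyl and thereby sets C9. The absolute configuration comes from the catalyst: in the E-iminium ion the benzyl group of the (2S,5S) amine covers the Re face of C9, so that the furan should add to the Si face and give the enantiomer drawn. The step needs face selectivity, retention of the enal geometry and ring closure that outruns loss of the silyl group; the geminal dimethyl group at C4 favours the folded conformer, tether and electronics ask for the same regiochemistry, and only two equivalents of water are present.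

Step 12
Reactants: 17 3-methylglutaric anhydride
Product: 18 (S)-5-methoxy-3-methyl-5-oxopentanoic acid
Conditions: (DHQD)2AQN (hydroquinidine anthraquinone-1,4-diyl diether, 10 mol %), MeOH (10 equiv), Et2O, −40 °C
Reagents that add atoms: methanol, CO
Why: Desymmetrising alcoholysis of a prochiral cyclic anhydride under general-base catalysis by a cinchona alkaloid diether; the catalyst distinguishes the two enantiotopic carbonyl groups and thereby sets C13.

Step 13
Reactants: 18 (S)-5-methoxy-3-methyl-5-oxopentanoic acid
Product: 19 methyl (R)-4-iodo-3-methylbutanoate
Conditions: PhI(OAc)2, I2, CCl4, hν (tungsten lamp), reflux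
Reagents that add atoms: iodine, II
Why: Hunsdiecker-type iododecarboxylation: the acyl hypoiodite formed from the acid fragments under light to CO2 and the primary C12 radical, which is trapped by iodine. C13 is not a radical site and keeps its configuration; the descriptor changes from S to R only because the CIP priorities change.

Step 14
Reactants: 19 methyl (R)-4-iodo-3-methylbutanoate
Product: 20 [(R)-4-methoxy-2-methyl-4-oxobutyl]triphenylphosphonium iodide
Conditions: PPh3, MeCN, reflux
Reagents that add atoms: triphenylphosphine, c1ccc(cc1)P(c1ccccc1)c1ccccc1
Why: SN2 quaternisation of the phosphine by the primary iodide, the standard entry to an ester-bearing alkylphosphonium salt.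

Step 15
Reactants: 20 [(R)-4-methoxy-2-methyl-4-oxobutyl]triphenylphosphonium iodide; 16 5α,8α-epoxy-6-(tert-butyldimethylsilyloxy)-12,13,14,15,16-pentanorlabd-6-en-11-al
Product: 22 methyl (11Z,13R)-5α,8α-epoxy-6-(tert-butyldimethylsilyloxy)labda-6,11-dien-15-oate, via phosphorus ylide 21 (not isolated)
Conditions: 20, NaN(SiMe3)2 (0.98 equiv), THF, −78 → 0 °C; then 16, −78 → 0 °C
Reagents that add atoms: none
Why: Wittig olefination with the non-stabilised ylide 21 (the phosphonium CH2 is more acidic than the ester α-CH2) forms C11=C12 at low temperature without excess base. C9 and C13 are not touched, and the expected Z geometry is irrelevant to the target.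

Step 16
Reactants: 22 methyl (11Z,13R)-5α,8α-epoxy-6-(tert-butyldimethylsilyloxy)labda-6,11-dien-15-oate
Product: 23 methyl (11Z,13R)-5α,8α-epoxy-6-oxolabd-11-en-15-oate
Conditions: Bu4NF, AcOH, THF, 0 °C
Reagents that add atoms: none
Why: Fluoride cleavage of the silyl enol ether; the buffer protonates the enolate at C7 before it can expel the C8 oxygen, and once C7 is saturated the adduct can no longer undergo cycloreversion.

Step 17
Reactants: 23 methyl (11Z,13R)-5α,8α-epoxy-6-oxolabd-11-en-15-oate
Product: 24 methyl (11Z,13R)-8α-hydroxy-6-oxolabd-11-en-15-oate
Conditions: SmI2 (2.5 equiv), THF–MeOH, −78 °C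
Reagents that add atoms: none
Why: Reductive cleavage of an α-alkoxy ketone by electron transfer: the ketyl expels only the C5–O bond, leaving the former furan oxygen as the C8α alkoxide. The trivalent samarium enolate is protonated by methanol at C5 from the α face, anti to the axial methyls on C4 and C10, which gives the trans ring fusion. The ester and the isolated alkene are inert at this temperature.

Step 18
Reactants: 24 methyl (11Z,13R)-8α-hydroxy-6-oxolabd-11-en-15-oate
Product: 25 methyl (11Z,13R)-6β,8α-dihydroxylabd-11-en-15-oate
Conditions: NaBH4, CeCl3·7H2O, MeOH, −40 → 0 °C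
Reagents that add atoms: none
Why: Luche-type borohydride reduction under weakly basic conditions that spare C5 and the β-hydroxy ketone; hydride enters from the α face because the β face of C6 is covered by the axial methyls on C4, C8 and C10, giving the axial 6β alcohol.

Step 19
Reactants: 25 methyl (11Z,13R)-6β,8α-dihydroxylabd-11-en-15-oate
Product: 26 methyl (11Z,13R)-6β-acetoxy-8α-hydroxylabd-11-en-15-oate
Conditions: Ac2O, DMAP, pyridine, 40 °C
Reagents that add atoms: acetic anhydride, CC(=O)OC(C)=O
Why: DMAP-catalysed acylation; the secondary 6β hydroxyl, although axial, should react ahead of the tertiary C8 hydroxyl.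

Step 20
Reactants: 26 methyl (11Z,13R)-6β-acetoxy-8α-hydroxylabd-11-en-15-oate
Product: 27 methyl (13S)-6β-acetoxy-8α-hydroxylabdan-15-oate (CNP0113148.1)
Conditions: H2 (1 atm), PtO2, EtOAc, 25 °C
Reagents that add atoms: none
Why: Heterogeneous hydrogenation of the disubstituted alkene over platinum, chosen over palladium to limit double-bond migration towards C13; esters and the tertiary alcohol are inert, and C13 changes only its descriptor (R to S) because C12 loses priority.

## Compound list

1 | 5-chloropentan-2-one | CC(=O)CCCCl | starting material
2 | 2-(3-chloropropyl)-2-methyl-1,3-dioxolane | CC1(CCCCl)OCCO1 | intermediate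
3 | isobutyronitrile | CC(C)C#N | starting material
4 | 2,2-dimethyl-5-(2-methyl-1,3-dioxolan-2-yl)pentanenitrile | CC1(CCCC(C)(C)C#N)OCCO1 | intermediate
5 | 2,2-dimethyl-6-oxoheptanenitrile | CC(=O)CCCC(C)(C)C#N | intermediate
6 | triethyl phosphonoacetate | CCOC(=O)CP(=O)(OCC)OCC | starting material
7 | ethyl (E)-7-cyano-3,7-dimethyloct-2-enoate | CCOC(=O)/C=C(\C)CCCC(C)(C)C#N | intermediate
8 | (E)-8-hydroxy-2,2,6-trimethyloct-6-enal | O=CC(C)(C)CCC/C(C)=C/CO | intermediate
9 | (E)-4,4,8-trimethyldec-8-en-1-yne-3,10-diol (racemic) | C#CC(O)C(C)(C)CCC/C(C)=C/CO | intermediate
10 | (E)-5,12-dihydroxy-6,6,10-trimethyldodec-10-en-3-yn-2-one (racemic) | CC(=O)C#CC(O)C(C)(C)CCC/C(C)=C/CO | intermediate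
11 | (3E,10E)-4-(diethylamino)-5,12-dihydroxy-6,6,10-trimethyldodeca-3,10-dien-2-one (racemic, not isolated) | CC(=O)/C=C(/N(CC)CC)C(O)C(C)(C)CCC/C(C)=C/CO | intermediate
12 | 2-[(E)-8-hydroxy-2,6-dimethyloct-6-en-2-yl]-5-methylfuran-3(2H)-one (racemic) | CC1=CC(=O)C(O1)C(C)(C)CCC/C(C)=C/CO | intermediate
13 | (E)-3,7-dimethyl-7-(5-methyl-3-oxo-2,3-dihydrofuran-2-yl)oct-2-enal (racemic) | CC1=CC(=O)C(O1)C(C)(C)CCC/C(C)=C/C=O | intermediate
14 | (E)-7-[3-(tert-butyldimethylsilyloxy)-5-methylfuran-2-yl]-3,7-dimethyloct-2-enal | Cc1cc(O[Si](C)(C)C(C)(C)C)c(o1)C(C)(C)CCC/C(C)=C/C=O | intermediate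
15 | iminium trifluoroacetate of 14 with (2S,5S)-5-benzyl-2-tert-butyl-3-methylimidazolidin-4-one (not isolated) | CC(C)(C)[C@H]1/[N+](=C/C=C(\C)CCCC(C)(C)c2oc(C)cc2O[Si](C)(C)C(C)(C)C)[C@@H](Cc2ccccc2)C(=O)N1C.[O-]C(=O)C(F)(F)F | intermediate
16 | 5α,8α-epoxy-6-(tert-butyldimethylsilyloxy)-12,13,14,15,16-pentanorlabd-6-en-11-al | O=C[C@@H]1[C@@]2(C)CCCC(C)(C)[C@@]23O[C@]1(C)C=C3O[Si](C)(C)C(C)(C)C | intermediate
17 | 3-methylglutaric anhydride | CC1CC(=O)OC(=O)C1 | starting material
18 | (S)-5-methoxy-3-methyl-5-oxopentanoic acid | COC(=O)C[C@@H](C)CC(=O)O | intermediate
19 | methyl (R)-4-iodo-3-methylbutanoate | COC(=O)C[C@@H](C)CI | intermediate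
20 | [(R)-4-methoxy-2-methyl-4-oxobutyl]triphenylphosphonium iodide | COC(=O)C[C@@H](C)C[P+](c1ccccc1)(c1ccccc1)c1ccccc1.[I-] | intermediate
21 | methyl (R)-3-methyl-4-(triphenyl-λ5-phosphanylidene)butanoate (not isolated) | COC(=O)C[C@@H](C)C=P(c1ccccc1)(c1ccccc1)c1ccccc1 | intermediate
22 | methyl (11Z,13R)-5α,8α-epoxy-6-(tert-butyldimethylsilyloxy)labda-6,11-dien-15-oate | COC(=O)C[C@@H](C)/C=C\[C@@H]1[C@@]2(C)CCCC(C)(C)[C@@]23O[C@]1(C)C=C3O[Si](C)(C)C(C)(C)C | intermediate
23 | methyl (11Z,13R)-5α,8α-epoxy-6-oxolabd-11-en-15-oate | COC(=O)C[C@@H](C)/C=C\[C@@H]1[C@@]2(C)CCCC(C)(C)[C@@]23O[C@]1(C)CC3=O | intermediate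
24 | methyl (11Z,13R)-8α-hydroxy-6-oxolabd-11-en-15-oate | COC(=O)C[C@@H](C)/C=C\[C@@H]1[C@@]2(C)CCCC(C)(C)[C@@H]2C(=O)C[C@@]1(C)O | intermediate
25 | methyl (11Z,13R)-6β,8α-dihydroxylabd-11-en-15-oate | COC(=O)C[C@@H](C)/C=C\[C@@H]1[C@@]2(C)CCCC(C)(C)[C@@H]2[C@H](O)C[C@@]1(C)O | intermediate
26 | methyl (11Z,13R)-6β-acetoxy-8α-hydroxylabd-11-en-15-oate | COC(=O)C[C@@H](C)/C=C\[C@@H]1[C@@]2(C)CCCC(C)(C)[C@@H]2[C@H](OC(C)=O)C[C@@]1(C)O | intermediate
27 | methyl (13S)-6β-acetoxy-8α-hydroxylabdan-15-oate (CNP0113148.1) | COC(=O)C[C@@H](C)CC[C@@H]1[C@@]2(C)CCCC(C)(C)[C@@H]2[C@H](OC(C)=O)C[C@@]1(C)O | target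

## Step count and least certain steps

Total: 20 steps. Longest linear sequence: 17 steps (steps 1–11 and 15–20). The side-chain branch (steps 12–14) takes 3 steps.

**Step 11 (key step, new method).** Several processes can defeat it.
- The C5–C10 bond joins two fully substituted carbons next to quaternary C4, so the cycloaddition may not proceed or may revert.
- The Michael-type intermediate may lose its silyl group before the second bond closes, which stops the reaction at a spiro furanone.
- The iminium ion of a β,β-disubstituted enal can equilibrate through a dienamine, which erodes the E geometry and with it the C9 configuration.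
- Face selectivity may be poor because the β-methyl group weakens the geometric control of the iminium ion, and an uncatalysed background reaction would be racemic.
- If the sense of induction is opposite to the one predicted, the (2R,5R) amine is used.

Fallback by known chemistry: from 14, a Lewis acid-promoted intramolecular Diels–Alder reaction of the furan (Me2AlCl, CH2Cl2, −78 °C) should give 16 together with the enantiomer of 16 F1 as the racemate, the relative configuration being fixed by the tether and the E alkene as before. The racemate is then submitted to the Wittig reaction of step 15 with the enantiopure ylide 21, which gives 22 and the ring-enantiomeric diastereomer of 22 F2. The two are diastereomers and are separated by chromatography, and the route is rejoined at 22.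

**Step 15 (Wittig union).** The aldehyde sits on C9 between two quaternary carbons, so addition of the ylide may be slow. A slow addition gives time for cycloreversion of the strained enol-ether adduct and for base-induced epimerisation at C9.

Fallback: the order is changed so that the bridge is locked first. From 16, buffered fluoride (Bu4NF, AcOH, THF, 0 °C) gives the keto aldehyde 5α,8α-epoxy-6-oxo-12,13,14,15,16-pentanorlabdan-11-al F3, which has no ring alkene and cannot revert. F3 is then treated with the salt-free ylide 21 at −78 °C; the aldehyde reacts in preference to the bridged ketone, and the product is 23, where the route is rejoined. The price is that the ketone is exposed to a basic reagent, so the ylide is kept as the limiting component.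

**Step 10 (O-silylation beside the enal).** The silyl triflate may also activate the enal and convert it into a silyl dienol ether, or the electron-rich silyloxyfuran may not survive isolation next to a free aldehyde.

Fallback: the enal is formed last. From 12, acetylation (Ac2O, pyridine) gives the allylic acetate of 12 F4. Silylation of its furanone (TBSOTf, Et3N, −78 °C) gives the silyloxyfuran acetate F5. Reductive removal of the acetate (iBu2AlH, CH2Cl2, −78 °C) gives the silyloxyfuran allylic alcohol F6, and MnO2 oxidation of F6 gives 14, where the route is rejoined.

**Step 19 (selective acetylation).** The 6β hydroxyl is axial and syn to three methyl groups, so acylation may need forcing conditions under which the tertiary C8 hydroxyl also reacts, or may stop short.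

Fallback: the tertiary hydroxyl is masked before the ketone is reduced. From 24, N-(trimethylsilyl)imidazole gives the C8 trimethylsilyl ether of 24 F7. Reduction as in step 18 gives the 6β alcohol F8. Forcing acetylation (Ac2O, DMAP, Et3N, 60 °C) gives the 6β acetate F9, and mild desilylation (HF·pyridine, THF, 0 °C) gives 26, where the route is rejoined.

**Step 20 (hydrogenation).** Migration of the double bond on the metal surface towards C12=C13 before saturation would scramble C13, and the alkene is flanked by two branched carbons and may react slowly.

Fallback: the metal is avoided altogether. From 26, diimide generated from 2-nitrobenzenesulfonohydrazide and Et3N in CH2Cl2 transfers hydrogen in a concerted syn fashion without alkene isomerisation and gives 27 directly; no new compound is involved.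

## Further compounds

F1 | step 11 | enantiomer of 16 (formed with 16 as the racemate) | O=C[C@H]1[C@]2(C)CCCC(C)(C)[C@]23O[C@@]1(C)C=C3O[Si](C)(C)C(C)(C)C
F2 | step 11 | ring-enantiomeric diastereomer of 22 (methyl (11Z,13R)-ester from F1) | COC(=O)C[C@@H](C)/C=C\[C@H]1[C@]2(C)CCCC(C)(C)[C@]23O[C@@]1(C)C=C3O[Si](C)(C)C(C)(C)C
F3 | step 15 | 5α,8α-epoxy-6-oxo-12,13,14,15,16-pentanorlabdan-11-al | O=C[C@@H]1[C@@]2(C)CCCC(C)(C)[C@@]23O[C@]1(C)CC3=O
F4 | step 10 | (E)-3,7-dimethyl-7-(5-methyl-3-oxo-2,3-dihydrofuran-2-yl)oct-2-en-1-yl acetate (racemic) | CC1=CC(=O)C(O1)C(C)(C)CCC/C(C)=C/COC(C)=O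
F5 | step 10 | (E)-7-[3-(tert-butyldimethylsilyloxy)-5-methylfuran-2-yl]-3,7-dimethyloct-2-en-1-yl acetate | Cc1cc(O[Si](C)(C)C(C)(C)C)c(o1)C(C)(C)CCC/C(C)=C/COC(C)=O
F6 | step 10 | (E)-7-[3-(tert-butyldimethylsilyloxy)-5-methylfuran-2-yl]-3,7-dimethyloct-2-en-1-ol | Cc1cc(O[Si](C)(C)C(C)(C)C)c(o1)C(C)(C)CCC/C(C)=C/CO
F7 | step 19 | methyl (11Z,13R)-6-oxo-8α-(trimethylsilyloxy)labd-11-en-15-oate | COC(=O)C[C@@H](C)/C=C\[C@@H]1[C@@]2(C)CCCC(C)(C)[C@@H]2C(=O)C[C@@]1(C)O[Si](C)(C)C
F8 | step 19 | methyl (11Z,13R)-6β-hydroxy-8α-(trimethylsilyloxy)labd-11-en-15-oate | COC(=O)C[C@@H](C)/C=C\[C@@H]1[C@@]2(C)CCCC(C)(C)[C@@H]2[C@H](O)C[C@@]1(C)O[Si](C)(C)C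
F9 | step 19 | methyl (11Z,13R)-6β-acetoxy-8α-(trimethylsilyloxy)labd-11-en-15-oate | COC(=O)C[C@@H](C)/C=C\[C@@H]1[C@@]2(C)CCCC(C)(C)[C@@H]2[C@H](OC(C)=O)C[C@@]1(C)O[Si](C)(C)C
F0 | step 20 | none | none
A1 | alternative 1 | 3-methylcyclohex-2-en-1-one | CC1=CC(=O)CCC1
A2 | alternative 1 | (4-methylpent-3-en-1-yl)magnesium bromide | CC(C)=CCC[Mg]Br
A3 | alternative 1 | methyl (R)-5-iodo-3-methylpentanoate | COC(=O)C[C@@H](C)CCI
A4 | alternative 1 | methyl 3-methyl-5-[2-methyl-2-(4-methylpent-3-en-1-yl)-6-oxocyclohexyl]pentanoate (ring B ketone, configuration as in the SMILES) | COC(=O)C[C@@H](C)CC[C@@H]1[C@@](C)(CCC=C(C)C)CCCC1=O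
A5 | alternative 2 | 2,6-dimethyl-1,4-benzoquinone | CC1=CC(=O)C=C(C)C1=O
A6 | alternative 2 | trimethyl[(4-methylpenta-1,3-dien-2-yl)oxy]silane | C=C(O[Si](C)(C)C)C=C(C)C
A7 | alternative 2 | trans-fused 11,12,13,14,15,16-hexanorlabd-7-ene-2,6,9-trione | O=C1[C@@]2(C)CC(=O)CC(C)(C)[C@@H]2C(=O)C=C1C
A8 | alternative 3 | dimethyl 2-[(E)-2,6-dimethyl-8-oxonon-6-en-2-yl]propanedioate | COC(=O)C(C(=O)OC)C(C)(C)CCC/C(C)=C/C(C)=O
A9 | alternative 3 | bicyclic 6,8-dione with a C5 methoxycarbonyl group and the C10 methyl (methyl 6,8-dioxo-11,12,13,14,15,16,17-heptanorlabdane-5-carboxylate type, configuration as in the SMILES) | O=C1C[C@@]2(C)CCCC(C)(C)[C@]2(C(=O)OC)C(=O)C1
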